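If one molecule of substrate is followed through a stirred flow tank, its chances at each fork give an estimate of the share that ends as target.

    substrate ⇌ intermediate A (K1 = 0.47, k1 = 0.24 h⁻¹)
    intermediate B ⇌ intermediate C (k2 = 0.017 h⁻¹)
    intermediate C → target (k3 = 0.15 h⁻¹)
    substrate ⇌ intermediate C (K4 = 12, k4 = 0.50 h⁻¹)
    intermediate B ⇌ substrate (k5 = 0.049 h⁻¹)
    2 substrate → self-condensation product (k6 = 0.0084 M⁻¹ h⁻¹)
    intermediate A ⇌ intermediate B (K7 = 1.2, k7 = 0.28 h⁻¹)

| setting | larch | alder | birch | oak |
|---|---|---|---|---|
| substrate | 0.050 M | 0.050 M | 0.050 M | 0.050 M |
| remark | one stirred flow tank at steady state, fed with the mixture as stated, mean residence time 240 min | a tube with plug flow, the mixed feed as stated, residence time 80 min | a single well-mixed tank run continuously and read at steady state, 80 min in it on average | a closed flask charged with all of it at once and left for 80 min |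
| time |  | 80 min |  | 80 min |

- percentages count the substrate that a species holds: one self-condensation product counts as two
- a doubled species enters its step squared and goes two at a time
- the stated concentrations are those of everything mixed, before any reaction; amounts are the same in each set-up
- run time (alder): 80 min

1. the set-up with the highest amount of target at the outlet or at the end, in percent of the substrate put in ("none" if the first two lie within 2 percentage points) (larch / alder / birch / oak / none)
2. amount of target at the outlet or at the end, in percent of the substrate put in, larch
3. amount of target at the outlet or at the end, in percent of the substrate put in, alder
4. amount of target at the outlet or at the end, in percent of the substrate put in, birch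
5. amount of target at the outlet or at the end, in percent of the substrate put in, oak

**First instants.** Take larch. A flow tank washes a molecule out at the rate w, one over the residence time, here 0.250 h⁻¹. A molecule entering larch stands on substrate. It passes to intermediate C at 0.50 h⁻¹ and to intermediate A at 0.24 h⁻¹. Its passage to intermediate B, at 0.0276 h⁻¹, is slower than either, so my reckoning drops it. Self-condensation at the feed concentration takes 8.40 × 10⁻⁴ h⁻¹, far less than the step to intermediate C, so my reckoning drops it and every fork becomes first order.

**The middle.** On intermediate A the molecule returns to substrate at 0.511 h⁻¹, moves to intermediate B at 0.28 h⁻¹, or washes out. I count intermediate B as lost, so the chance of return is ρ = 0.491. The chance σ that substrate reaches intermediate C before leaving, a branching ratio, is the rate to intermediate C over the sum of that rate, w and the unreturned part of the rate to intermediate A. In larch σ = 0.573.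

**The end.** On intermediate C the molecule goes to target at 0.15 h⁻¹, back to substrate at 0.0417 h⁻¹, or out. Its way to intermediate B, at 7.99 × 10⁻⁴ h⁻¹, is slower than the step to target, so my reckoning drops it. These rates give a chance π = 0.340 of target and β = 0.0943 of return. A returned molecule tries again, so σπ is divided by one minus σβ. This gives the tank chance P, the chance that an entering molecule of substrate leaves as target: 20.6% in larch.

**Other vessels.** In birch, w is 0.750 h⁻¹ and P comes to 5.74%. Alder and oak each hold every molecule for 80 min, so I reckon them alike, as two steps in a row with substrate leaving at 0.740 h⁻¹. That gives 4.59%. My reckoning therefore puts larch highest.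

The forecast gives 20.8% for larch, 5.67% for birch, and 4.53% and 4.53% for alder and oak, choosing larch: “Larch is best because its residence time is three times longer”.

**The result.** The simulation gives 20.8% in larch, 5.67% in birch, 4.53% in alder and 4.53% in oak, with larch best. The tank chance for larch lies 0.20 percentage points below its simulated value. Setting ρ to zero in P, as for a larch in which intermediate A cannot return to substrate, lowers σ to 0.505 and P from 20.6% to 18.0%. The simulated larch with that return struck out stands at 18.0%.

The numbers of this flask are invented; the result is computed.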